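Numbering (ent-kaurane): ring A = C1–C5, C10; C6 = CH2OH carbon; C7 = lactone C=O; C8, C9; ring C = C11–C14; C15 = ketone; C16; C17 = methyl; C20 = lactone CH2.
Retrosynthesis: ring D is a β-hydroxy cyclopentanone (C15=O, C16–H, bridgehead C13–OH that cannot dehydrate), and C8 lies between C7=O and C15=O and 1,4 to C13=O. C13–C16 (aldol) and C8–C14 (oxidative enolate coupling) are therefore cut together, then C9–C11, C8–C15, the lactone C–O, C10–C9, C10–C20 and C5–C6.
Forward: 4,4-dimethylcyclohexadienone, then ring A with C6, then the C10 quaternary centre and the spiro-lactone, then the α-propionyl unsaturated lactone, then the C9 side chain, then rings C and D in one operation, then C16 adjustment and desilylation.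
Stereochemistry: C5 from a catalyst-controlled conjugate addition; C10 and C9 by additions anti to the C5 side; C8 and C13 from the tether in the key step; C16 by exo-face protonation in the last step.

Key step: step 11

Step 1
Reactants: 1 4,4-dimethylcyclohex-2-en-1-one
Product: 2 4,4-dimethylcyclohexa-2,5-dien-1-one
Conditions: DDQ, 1,4-dioxane, reflux
Reagents that add atoms: none
Why: Quinone dehydrogenation is the standard route from 4,4-disubstituted cyclohexenones, which cannot aromatise, to the cross-conjugated dienones.

Step 2
Reactants: 2 4,4-dimethylcyclohexa-2,5-dien-1-one; 3 (chloromethyl)(isopropoxy)dimethylsilane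
Product: 5 (S)-5-(hydroxymethyl)-4,4-dimethylcyclohex-2-en-1-one, via silyl ketone 4 (not isolated)
Conditions: 3, Mg, THF; CuBr·SMe2 (5 mol %), the appropriate Josiphos enantiomer (1-[2-(diphenylphosphino)ferrocenyl]ethyldicyclohexylphosphine, 6 mol %), t-BuOMe, −78 °C, then aq. NH4Cl; KF, KHCO3, 30% H2O2, THF/MeOH, 0 °C to rt
Reagents that add atoms: hydrogen peroxide, OO
Why: Copper-catalysed asymmetric conjugate addition of a Grignard reagent with a ferrocenyl diphosphine should desymmetrise the prochiral dienone and set C5 (whichever ligand antipode gives (S)-4 is taken), and Tamao–Fleming oxidation then converts the C–Si bond into C6–OH without touching the stereocentre.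

Step 3
Reactants: 5 (S)-5-(hydroxymethyl)-4,4-dimethylcyclohex-2-en-1-one
Product: 6 (S)-5-{[tert-butyl(dimethyl)silyl]oxymethyl}-4,4-dimethylcyclohex-2-en-1-one
Conditions: TBSCl, imidazole, DMF, rt
Reagents that add atoms: tert-butyldimethylsilyl chloride, CC(C)(C)[Si](C)(C)Cl
Why: Standard silylation of the primary alcohol carries C6–OH through the enolate chemistry that follows.

Step 4
Reactants: 6 (S)-5-{[tert-butyl(dimethyl)silyl]oxymethyl}-4,4-dimethylcyclohex-2-en-1-one
Product: 7 hydroxymethylene ketone (6-(hydroxymethylene) derivative of 6, C5 unchanged)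
Conditions: NaH, HCO2Et, THF, 0 °C to rt; aq. HCl
Reagents that add atoms: ethyl formate, CCOC=O
Why: Claisen condensation with ethyl formate at C10, the only enolisable position (C4 is quaternary), gives the stabilised hydroxymethylene ketone and brings in C20.

Step 5
Reactants: 7 hydroxymethylene ketone; 8 methyl acrylate
Product: 9 keto aldehyde ester (methyl 3-[6-{[tert-butyl(dimethyl)silyl]oxymethyl}-1-formyl-5,5-dimethyl-2-oxocyclohex-3-en-1-yl]propanoate, propanoate chain trans and formyl group cis to the silyloxymethyl group)
Conditions: 8, DBU (0.2 equiv), MeCN, rt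
Reagents that add atoms: none
Why: Base-catalysed Michael addition of the planar β-keto aldehyde anion should take place on the face opposite the neighbouring C5 silyloxymethyl group, which sets C10 with the C9 chain trans and the formyl carbon C20 cis to C6.

Step 6
Reactants: 9 keto aldehyde ester
Product: 11 spiro-lactone ((6S,7R)-7-{[tert-butyl(dimethyl)silyl]oxymethyl}-8,8-dimethyl-2-oxaspiro[5.5]undec-9-ene-3,11-dione), via hydroxy ester 10 (not isolated)
Conditions: NaBH4, CH2Cl2/MeOH, −78 °C; then TsOH (cat.), CH2Cl2, rt
Reagents that add atoms: none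
Why: Borohydride at low temperature should reduce the aldehyde much faster than the hindered conjugated ketone or the ester, and the δ-hydroxy ester then closes to the six-membered lactone under acid catalysis (chemoselective reduction, lactonisation).

Step 7
Reactants: 11 spiro-lactone; 12 N-methoxy-N-methylpropanamide
Product: 13 β-keto lactone (4-propanoyl derivative of 11, propanoyl group on C8; C8 epimers and enol)
Conditions: LiN(SiMe3)2 (2.2 equiv), THF, −78 °C; 12, −78 to 0 °C; aq. NH4Cl
Reagents that add atoms: none
Why: Claisen-type C-acylation of the lactone lithium enolate (C8 is the only enolisable position) with an N-methoxy-N-methylamide stops at the chelated tetrahedral adduct, which releases the β-keto lactone on work-up.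

Step 8
Reactants: 13 β-keto lactone
Product: 15 alkylidene β-keto lactone (4-propanoyl-4,5-didehydro derivative of 11, C8=C9), via selenide 14 (not isolated)
Conditions: PhSeCl, pyridine, CH2Cl2, 0 °C; then 30% H2O2, 0 °C to rt
Reagents that add atoms: phenylselenyl chloride, Cl[Se]c1ccccc1 (its PhSe group is present only in 14)
Why: α-Selenenylation of the 1,3-dicarbonyl followed by selenoxide syn-elimination, for which only the C9 hydrogens are available, gives the doubly activated C8=C9 alkene.

Step 9
Reactants: 15 alkylidene β-keto lactone; 16 2-(2-bromoethyl)-2-methyl-1,3-dioxolane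
Product: 17 conjugate adduct (13 carrying a 2-(2-methyl-1,3-dioxolan-2-yl)ethyl group on C9, anti to the C10–C5 bond)
Conditions: 16, Mg, THF; CuBr·SMe2 (20 mol %), THF, −78 °C; then 15; aq. NH4Cl
Reagents that add atoms: none
Why: Copper-catalysed conjugate addition of the Grignard reagent to the alkylidene 1,3-dicarbonyl (far more electrophilic than the ring A enone, whose β-carbon is neopentylic) should occur on the lactone face turned to the flat C1 carbonyl side of ring A, anti to the C10–C5 bond, which sets C9.

Step 10
Reactants: 17 conjugate adduct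
Product: 18 triketone (13 carrying a 3-oxobutyl group on C9)
Conditions: PPTS, acetone/H2O, 50 °C
Reagents that add atoms: water, O
Why: Mild acid-catalysed acetal hydrolysis frees the methyl ketone (C13, C14) while the primary silyl ether survives.

Step 11
Reactants: 18 triketone
Product: 20 tetracyclic ketol (6-O-TBS ether of the target, both C16 epimers), via diketone 19 (not isolated)
Conditions: LiN(iPr)2 (2.2 equiv), THF, −78 °C; [Fe(DMF)3Cl2][FeCl4] (1.1 equiv), −78 to 0 °C; then DBU, 0 °C to rt
Reagents that add atoms: none
Why: LiN(iPr)2 removes first the C8–H of the β-keto lactone and then, under kinetic control, a proton of the methyl ketone (C14), the dicarbonyl monoanion shielding C16; one-electron oxidation of the more electron-rich ketone enolate by the ferric salt gives the C14 α-keto radical, which adds to C8 of the neighbouring enolate (6-exo-trig, ring C), and a second oxidation delivers 1,4-diketone 19, the closest known reaction type being the intramolecular oxidative heterocoupling of a ketone enolate with a malonate-type enolate. DBU then equilibrates the enolates of 19 and only the C16 enolate of the propionyl group finds an unstrained partner, adding to the C13 carbonyl in a 5-(enolendo)-exo-trig aldol, the ordinary mode of 1,4-diketone cyclisation, which closes ring D and completes the bicyclo[3.2.1]octane. C8 is set by the tether: A(1,3) strain with the exocyclic enolate should hold the C9 side chain pseudo-axial on the lactone, so that C14 is delivered to the same face and ring C is cis-fused to the lactone (C15 cis to H9). C13 follows from C8, because the axial propionyl group can reach the ring C carbonyl from one face only and the hydroxyl must end exo at the bridgehead, while C16 is left open here and is fixed in step 13. The step needs enolisation at C14 in preference to C12 and C16 and C–C in preference to O–C coupling: kinetic deprotonation of the methyl group, the four-membered ring that coupling through C12 would require, and the radical pathway should secure them, and the ketol is the resting point because dehydration is forbidden at the bridgehead.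

Step 12
Reactants: 20 tetracyclic ketol
Product: 21 bis(trimethylsilyl) derivative (13-O-trimethylsilyl ether and C15 trimethylsilyl enol ether, C15=C16, of 20)
Conditions: Me3SiOTf, Et3N, CH2Cl2, 0 °C
Reagents that add atoms: trimethylsilyl trifluoromethanesulfonate, C[Si](C)(C)OS(=O)(=O)C(F)(F)F
Why: Silyl triflate and amine silylate the tertiary alcohol (blocking retro-aldol) and convert the C15 ketone into its silyl enol ether at C16, its only α-position bearing hydrogen, so that both C16 epimers converge on one compound.

Step 13
Reactants: 21 bis(trimethylsilyl) derivative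
Product: 22 target, CNP0533761.1
Conditions: HF·pyridine, pyridine/THF, 0 °C to rt
Reagents that add atoms: none
Why: Kinetic protodesilylation of the silyl enol ether should deliver the proton to C16 from the exo face (the side of the one-carbon bridge C14, away from the three-carbon bridge C9–C11–C12), leaving the methyl group endo as in the target, while fluoride removes the two other silyl groups.

Compound list
1 | 4,4-dimethylcyclohex-2-en-1-one | CC1(C)CCC(=O)C=C1 | starting material
2 | 4,4-dimethylcyclohexa-2,5-dien-1-one | CC1(C)C=CC(=O)C=C1 | intermediate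
3 | (chloromethyl)(isopropoxy)dimethylsilane | CC(C)O[Si](C)(C)CCl | starting material
4 | (S)-5-{[isopropoxy(dimethyl)silyl]methyl}-4,4-dimethylcyclohex-2-en-1-one | CC(C)O[Si](C)(C)C[C@H]1CC(=O)C=CC1(C)C | intermediate
5 | (S)-5-(hydroxymethyl)-4,4-dimethylcyclohex-2-en-1-one | OC[C@H]1CC(=O)C=CC1(C)C | intermediate
6 | (S)-5-{[tert-butyl(dimethyl)silyl]oxymethyl}-4,4-dimethylcyclohex-2-en-1-one | CC(C)(C)[Si](C)(C)OC[C@H]1CC(=O)C=CC1(C)C | intermediate
7 | hydroxymethylene ketone (6-(hydroxymethylene) derivative of 6) | CC(C)(C)[Si](C)(C)OC[C@H]1C(=CO)C(=O)C=CC1(C)C | intermediate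
8 | methyl acrylate | C=CC(=O)OC | starting material
9 | keto aldehyde ester (methyl 3-[6-{[tert-butyl(dimethyl)silyl]oxymethyl}-1-formyl-5,5-dimethyl-2-oxocyclohex-3-en-1-yl]propanoate, chain trans and formyl cis to the silyloxymethyl group) | COC(=O)CC[C@]1(C=O)C(=O)C=CC(C)(C)[C@H]1CO[Si](C)(C)C(C)(C)C | intermediate
10 | hydroxy ester (1-(hydroxymethyl) analogue of 9) | COC(=O)CC[C@]1(CO)C(=O)C=CC(C)(C)[C@H]1CO[Si](C)(C)C(C)(C)C | intermediate
11 | spiro-lactone, (6S,7R)-7-{[tert-butyl(dimethyl)silyl]oxymethyl}-8,8-dimethyl-2-oxaspiro[5.5]undec-9-ene-3,11-dione | O=C1CC[C@]2(CO1)C(=O)C=CC(C)(C)[C@H]2CO[Si](C)(C)C(C)(C)C | intermediate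
12 | N-methoxy-N-methylpropanamide | CCC(=O)N(C)OC | starting material
13 | β-keto lactone (4-propanoyl derivative of 11; C8 epimers and enol) | CCC(=O)C1C[C@]2(COC1=O)C(=O)C=CC(C)(C)[C@H]2CO[Si](C)(C)C(C)(C)C | intermediate
14 | selenide (4-(phenylselanyl)-4-propanoyl derivative of 11) | CCC(=O)C1([Se]c3ccccc3)C[C@]2(COC1=O)C(=O)C=CC(C)(C)[C@H]2CO[Si](C)(C)C(C)(C)C | intermediate
15 | alkylidene β-keto lactone (4-propanoyl-4,5-didehydro derivative of 11, C8=C9) | CCC(=O)C1=C[C@]2(COC1=O)C(=O)C=CC(C)(C)[C@H]2CO[Si](C)(C)C(C)(C)C | intermediate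
16 | 2-(2-bromoethyl)-2-methyl-1,3-dioxolane | CC1(CCBr)OCCO1 | starting material
17 | conjugate adduct (13 with a 2-(2-methyl-1,3-dioxolan-2-yl)ethyl group on C9, anti to the C10–C5 bond) | CCC(=O)C1[C@@H](CCC2(C)OCCO2)[C@]3(COC1=O)C(=O)C=CC(C)(C)[C@H]3CO[Si](C)(C)C(C)(C)C | intermediate
18 | triketone (13 with a 3-oxobutyl group on C9) | CCC(=O)C1[C@@H](CCC(C)=O)[C@]2(COC1=O)C(=O)C=CC(C)(C)[C@H]2CO[Si](C)(C)C(C)(C)C | intermediate
19 | 1,4-diketone (ring C closed through C8–C14, cis-fused to the lactone; propionyl on C8, ketone at C13) | CCC(=O)[C@]12CC(=O)CC[C@H]1[C@]3(COC2=O)C(=O)C=CC(C)(C)[C@H]3CO[Si](C)(C)C(C)(C)C | intermediate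
20 | tetracyclic ketol (6-O-TBS ether of the target, both C16 epimers) | CC1C(=O)[C@]23C[C@@]1(O)CC[C@H]2[C@]1(COC3=O)C(=O)C=CC(C)(C)[C@H]1CO[Si](C)(C)C(C)(C)C | intermediate
21 | bis(trimethylsilyl) derivative (13-O-TMS ether and C15 TMS enol ether of 20) | CC1=C(O[Si](C)(C)C)[C@]23C[C@@]1(O[Si](C)(C)C)CC[C@H]2[C@]1(COC3=O)C(=O)C=CC(C)(C)[C@H]1CO[Si](C)(C)C(C)(C)C | intermediate
22 | CNP0533761.1 (13-hydroxy-6-hydroxy-1,15-dioxo-6,7-seco-ent-kaur-2-en-7,20-olide, 16-methyl endo) | C[C@H]1C(=O)[C@]23C[C@@]1(O)CC[C@H]2[C@]1(COC3=O)C(=O)C=CC(C)(C)[C@H]1CO | target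

Total step count: 13. Longest linear sequence: 13 steps (from 1; 3, 8, 12 and 16 are bought).

Steps most likely to fail

Step 11. The second enolisation may be unselective, the oxidation may give intermolecular or O–C coupling, and the two enolate sites may fail to meet. The fallback sets out from 15. Copper-catalysed conjugate addition of CH2=CHCH2CH2MgBr (CuBr·SMe2, THF, −78 °C) should give but-3-enyl β-keto lactone F1. Epoxidation of the terminal alkene with mCPBA gives epoxide F2. With Cs2CO3 in DMF the C8 enolate opens the epoxide at its terminal carbon C14 (6-exo-tet) to give hydroxy ketone F3, with ring C closed. Oxidation with DMP (1,1,1-triacetoxy-1,1-dihydro-1,2-benziodoxol-3(1H)-one) brings the route back at 19, which DBU closes to 20 as in step 11.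

Step 2. Enantiofacial discrimination may be poor with the bulky silylmethyl Grignard reagent, and 1,2-addition may compete. The fallback sets out from 2. The same Grignard reagent with CuBr·SMe2 alone, followed by Tamao–Fleming oxidation, gives racemic alcohol F4. Lipase-catalysed acetylation (Pseudomonas cepacia lipase, vinyl acetate) removes the faster-reacting enantiomer as acetate F5 (written for the (R)-enantiomer). The unreacted (S)-alcohol is 5, where the route is rejoined; the cost is half of the material.

Step 13. Protonation of the C15–C16 enol may show poor facial selectivity, or acid may equilibrate C16 toward the exo-methyl epimer during desilylation. The fallback sets out from 21. PhSeCl converts the silyl enol ether into α-seleno ketone F6. Oxidation with H2O2 and selenoxide elimination, which can run only toward the methyl group, give 16-methylene ketone F7. Hydrogenation with RhCl(PPh3)3 under H2 should reduce the 1,1-disubstituted exocyclic alkene from its exo face, in preference to the hindered ring A enone, to give silyl-protected ketone F8. HF·pyridine then returns the route at 22.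

Further compounds
F1 | step 11 | but-3-enyl β-keto lactone (13 with a but-3-enyl group on C9) | CCC(=O)C1[C@@H](CCC=C)[C@]2(COC1=O)C(=O)C=CC(C)(C)[C@H]2CO[Si](C)(C)C(C)(C)C
F2 | step 11 | epoxide (13 with a 2-(oxiran-2-yl)ethyl group on C9) | CCC(=O)C1[C@@H](CCC3CO3)[C@]2(COC1=O)C(=O)C=CC(C)(C)[C@H]2CO[Si](C)(C)C(C)(C)C
F3 | step 11 | hydroxy ketone (13-hydroxy analogue of 19, C13 epimers) | CCC(=O)[C@]12CC(O)CC[C@H]1[C@]3(COC2=O)C(=O)C=CC(C)(C)[C@H]3CO[Si](C)(C)C(C)(C)C
F4 | step 2 | racemic 5-(hydroxymethyl)-4,4-dimethylcyclohex-2-en-1-one | OCC1CC(=O)C=CC1(C)C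
F5 | step 2 | (R)-(6,6-dimethyl-5-oxocyclohex-3-en-1-yl)methyl acetate, i.e. acetate of the (R)-enantiomer of 5 | CC(=O)OC[C@@H]1CC(=O)C=CC1(C)C
F6 | step 13 | α-seleno ketone (16-phenylselanyl derivative of 20, 13-O-TMS ether) | CC1([Se]c2ccccc2)C(=O)[C@]34C[C@@]1(O[Si](C)(C)C)CC[C@H]3[C@]1(COC4=O)C(=O)C=CC(C)(C)[C@H]1CO[Si](C)(C)C(C)(C)C
F7 | step 13 | 16-methylene ketone (13-O-TMS, 6-O-TBS) | C=C1C(=O)[C@]23C[C@@]1(O[Si](C)(C)C)CC[C@H]2[C@]1(COC3=O)C(=O)C=CC(C)(C)[C@H]1CO[Si](C)(C)C(C)(C)C
F8 | step 13 | 13-O-TMS, 6-O-TBS ether of the target (16-methyl endo) | C[C@H]1C(=O)[C@]23C[C@@]1(O[Si](C)(C)C)CC[C@H]2[C@]1(COC3=O)C(=O)C=CC(C)(C)[C@H]1CO[Si](C)(C)C(C)(C)C
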